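**Retrosynthetic overview**
1. Target 15 ⇐ 1β,2β-epoxy-3-ketone 14 ⇐ Δ1-3-ketone 13; ring A is only adjusted in oxidation state, at the very end.
2. Key disconnection: the 12α-hydroxy bicyclo[3.2.1]octane (rings C/D) ⇐ ent-atisane-type bicyclo[2.2.2]octenyl C13 sulfonate 11, by a biogenetic-type cationic 1,2-shift of C16 (C12→C13) with water capture at C12.
3. Bicyclo[2.2.2] ketone 9 ⇐ C12–C16 Pd(II) enolate–olefin closure of allyl ketone 7 ⇐ Grob fragmentation of a 13-OH/17-OTs pair; the unwanted 13-oxygen ends as the leaving group.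
4. Ring order: rings A, B and the 19,10-lactone come intact from gibberellic acid 1; ring D is opened, the bridged ring is closed (C12–C16), the Wagner–Meerwein shift gives the final rings C/D, then ring A is oxidised.

Assumption: α/β follow gibberellin usage (19,10-lactone oxygen = α face); GA numbering is kept for all intermediates, also after the C13–C16 bond is cleaved. Nothing here has been run; selectivities are predictions from mechanism and analogy.

**Step 1**
Reactants: 1 gibberellic acid (GA3)
Product: 2 GA3 methoxymethyl ester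
Conditions: MOMCl (1.1 equiv), Et3N, CH2Cl2–THF, 0 °C
Reagents that add atoms: chloromethyl methyl ether, COCCl
Why: Carboxylate O-alkylation (SN2) masks the 7-acid so that it cannot lactonise onto the allyl group under Pd(II) in step 5 or be activated by TsCl in step 4, while the alcohols stay free at 0 °C.

**Step 2**
Reactants: 2 GA3 methoxymethyl ester
Product: 4 16,17-dihydro-17-hydroxy-GA3 methoxymethyl ester, via C17 9-BBN adduct 3 (not isolated)
Conditions: 9-BBN (4 equiv), THF, 0 °C → rt; then 30% H2O2, pH 7 phosphate buffer, 0 °C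
Reagents that add atoms: 9-borabicyclo[3.3.1]nonane, C1CC2CCCC(C1)B2; hydrogen peroxide, OO
Why: Anti-Markovnikov hydroboration–oxidation, 9-BBN reacting with the 1,1-disubstituted exocyclic alkene far faster than with the ring-A cis-alkene; H goes to C16 from the open exo face, but C16 becomes sp2 again in step 4, so its configuration does not matter.

**Step 3**
Reactants: 4 16,17-dihydro-17-hydroxy-GA3 methoxymethyl ester
Product: 5 Δ1-3-ketone 13,17-diol
Conditions: activated MnO2 (20 equiv), CH2Cl2–acetone, rt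
Reagents that add atoms: none
Why: Allylic-alcohol oxidation with MnO2 touches only the 3β-OH (primary 17-OH and tertiary 13-OH are inert) and gives a non-enolisable enone (C4 and C10 quaternary) that tolerates the bases and acid used later.

**Step 4**
Reactants: 5 Δ1-3-ketone 13,17-diol
Product: 7 13,16-seco allyl ketone, via C17 tosylate 6 (not isolated)
Conditions: TsCl, pyridine, DMAP (cat.), CH2Cl2, 0 °C; then NaH, THF, 0 °C → rt
Reagents that add atoms: p-toluenesulfonyl chloride, Cc1ccc(cc1)S(=O)(=O)Cl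
Why: Selective sulfonylation of the primary alcohol, then Grob (Wharton-type) fragmentation of the γ-tosyloxy tertiary alkoxide: C13 becomes C=O, the C13–C16 bond cleaves anti to C17–OTs and C16=C17 forms, with relief of bicyclic strain (the endo CH2OTs is trans to O13 on ring D, so oxetane closure cannot compete).

**Step 5**
Reactants: 7 13,16-seco allyl ketone
Product: 9 ent-atisane-type enedione, via TMS enol ether 8 (not isolated)
Conditions: LDA (1.05 equiv), TMSCl (in situ), THF, –78 °C; then Pd(OAc)2 (10 mol %), O2 (1 atm), DMSO, 45 °C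
Reagents that add atoms: chlorotrimethylsilane, C[Si](C)(C)Cl
Why: Kinetic enolisation at the less hindered C12 (C14 is neopentyl), then Saegusa–Ito/Kende–Toyota Pd(II) cycloalkenylation: the Pd enolate adds 6-exo to the terminal alkene and β-hydride elimination restores the exocyclic C16=C17; the C12–C16 bond can only form on the ring-C face that carries the C8 allyl arm, which fixes the new bridgehead C12.

**Step 6**
Reactants: 9 ent-atisane-type enedione
Product: 10 ent-atisane-type 13-alcohol
Conditions: NaBH4 (0.5 equiv), MeOH–CH2Cl2 (1:1), –78 °C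
Reagents that add atoms: none
Why: Chemoselective borohydride reduction of the saturated bicyclic ketone over the conjugated, neopentyl C3 enone at low temperature; hydride enters from the open face beside the sp2 C16 bridge, so the 13-OH points toward the C9–C11 bridge, antiperiplanar to the C12–C16 bond.

**Step 7**
Reactants: 10 ent-atisane-type 13-alcohol
Product: 13 12α-hydroxy-3-oxo-1,2-didehydro-GA9, via C13 mesylate 11 (not isolated), via rearranged methoxymethyl ester 12 (not isolated)
Conditions: MsCl, Et3N, CH2Cl2, –20 °C; then acetone–H2O (3:1), 60 °C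
Reagents that add atoms: methanesulfonyl chloride, CS(=O)(=O)Cl; water, O
Why: Biogenetic-type Wagner–Meerwein (homoallyl–cyclopropylcarbinyl) rearrangement within the ent-atisyl/ent-kauranyl cation manifold: ionisation is assisted by the antiperiplanar C12–C16 bond and the 16-ene, C16 migrates from C12 to C13 with inversion (giving the natural C13 bridgehead) through a bridged trachylobane-like cation, and water adds to C12 anti to C16, which sets the 12α-OH; the MsOH released also cleaves the MOM ester.

**Step 8**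
Reactants: 13 12α-hydroxy-3-oxo-1,2-didehydro-GA9
Product: 14 1β,2β-epoxy-12α-hydroxy-3-oxo-GA9
Conditions: t-BuOOH (decane), DBU (2.2 equiv), CH2Cl2, 0 °C
Reagents that add atoms: tert-butyl hydroperoxide, CC(C)(C)OO
Why: Weitz–Scheffer nucleophilic epoxidation under hydroxide-free conditions (avoids retro-Claisen of the β-keto lactone); t-BuOO– adds to C1 anti to the axial C10–O bond, as with 4-oxygenated cyclohexenones, giving the 1β,2β-epoxide.

**Step 9**
Reactants: 14 1β,2β-epoxy-12α-hydroxy-3-oxo-GA9
Product: 15 1β,12α-dihydroxy-3-oxo-GA9 (target)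
Conditions: SmI2 (3 equiv), THF–MeOH, –90 °C; pH 7 buffer
Reagents that add atoms: none
Why: SmI2 reductive cleavage of the Cα–O bond of an α,β-epoxy ketone (Molander) gives the β-hydroxy ketone without touching C1, so the 1β-OH set in step 8 is retained, and the low temperature avoids dehydration or retro-aldol.

**Compound list**
1 | gibberellic acid (GA3): 3β,13-dihydroxy-1,16-diene, 19,10-lactone, 7-oic acid | C=C1C[C@]23C[C@@]1(O)CC[C@H]2[C@]12OC(=O)[C@](C)([C@@H](O)C=C1)[C@H]2[C@@H]3C(=O)O | starting material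
2 | GA3 methoxymethyl (MOM) ester | C=C1C[C@]23C[C@@]1(O)CC[C@H]2[C@]12OC(=O)[C@](C)([C@@H](O)C=C1)[C@H]2[C@@H]3C(=O)OCOC | intermediate
3 | C17-(9-borabicyclo[3.3.1]non-9-yl) adduct of 2 (16-H exo; not isolated) | C1CC2CCCC(C1)B2C[C@H]1C[C@]23C[C@@]1(O)CC[C@H]2[C@]12OC(=O)[C@](C)([C@@H](O)C=C1)[C@H]2[C@@H]3C(=O)OCOC | intermediate
4 | 16,17-dihydro-17-hydroxy-GA3 MOM ester (16-H exo, CH2OH endo, i.e. trans to 13-OH on ring D; 3β,13,17-triol) | OC[C@H]1C[C@]23C[C@@]1(O)CC[C@H]2[C@]12OC(=O)[C@](C)([C@@H](O)C=C1)[C@H]2[C@@H]3C(=O)OCOC | intermediate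
5 | 3-oxo (Δ1-3-ketone) analogue of 4; 13,17-diol | OC[C@H]1C[C@]23C[C@@]1(O)CC[C@H]2[C@]12OC(=O)[C@](C)(C(=O)C=C1)[C@H]2[C@@H]3C(=O)OCOC | intermediate
6 | 17-O-tosylate of 5 (not isolated) | Cc1ccc(cc1)S(=O)(=O)OC[C@H]1C[C@]23C[C@@]1(O)CC[C@H]2[C@]12OC(=O)[C@](C)(C(=O)C=C1)[C@H]2[C@@H]3C(=O)OCOC | intermediate
7 | 13,16-seco allyl ketone: ring C is a cyclohexan-13-one, C8 carries CH2CH=CH2 (C15–C17); Δ1-3-ketone, 19,10-lactone and 7-CO2MOM unchanged; C4, C5, C6, C8, C9, C10 as in GA3 | C=CC[C@]23CC(=O)CC[C@H]2[C@]12OC(=O)[C@](C)(C(=O)C=C1)[C@H]2[C@@H]3C(=O)OCOC | intermediate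
8 | 13-trimethylsilyloxy-Δ12 enol ether of 7 (not isolated) | C=CC[C@]23CC(O[Si](C)(C)C)=CC[C@H]2[C@]12OC(=O)[C@](C)(C(=O)C=C1)[C@H]2[C@@H]3C(=O)OCOC | intermediate
9 | ent-atisane-type enedione: bicyclo[2.2.2]octane C/D (bridgeheads C8, C12; new C12–C16 bond on the face of the C8 arm), 16-methylene, 13-ketone; Δ1-3-ketone, lactone, MOM ester | C=C1C[C@]23CC(=O)[C@H]1C[C@H]2[C@]12OC(=O)[C@](C)(C(=O)C=C1)[C@H]2[C@@H]3C(=O)OCOC | intermediate
10 | 13-alcohol of 9; OH on the side of the C9–C11 bridge, anti to the C12–C16 bond | C=C1C[C@]23C[C@@H](O)[C@H]1C[C@H]2[C@]12OC(=O)[C@](C)(C(=O)C=C1)[C@H]2[C@@H]3C(=O)OCOC | intermediate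
11 | 13-mesylate of 10 (not isolated) | C=C1C[C@]23C[C@@H](OS(C)(=O)=O)[C@H]1C[C@H]2[C@]12OC(=O)[C@](C)(C(=O)C=C1)[C@H]2[C@@H]3C(=O)OCOC | intermediate
12 | 12α-hydroxy-3-oxo-1,2-didehydro-GA9 MOM ester (gibberellane C/D restored; 12-OH axial, anti to C13–C16; not isolated) | C=C1C[C@]23C[C@H]1[C@@H](O)C[C@H]2[C@]12OC(=O)[C@](C)(C(=O)C=C1)[C@H]2[C@@H]3C(=O)OCOC | intermediate
13 | 12α-hydroxy-3-oxo-1,2-didehydro-GA9 (12α-hydroxy-3-dehydro-GA7), free 7-acid | C=C1C[C@]23C[C@H]1[C@@H](O)C[C@H]2[C@]12OC(=O)[C@](C)(C(=O)C=C1)[C@H]2[C@@H]3C(=O)O | intermediate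
14 | 1β,2β-epoxy-12α-hydroxy-3-oxo-GA9 (epoxide trans to the lactone oxygen) | C=C1C[C@]23C[C@H]1[C@@H](O)C[C@H]2[C@]12OC(=O)[C@](C)(C(=O)[C@H]4O[C@@H]14)[C@H]2[C@@H]3C(=O)O | intermediate
15 | 1β,12α-dihydroxy-3-oxo-GA9 (CNP0259985.1) | C=C1C[C@]23C[C@H]1[C@@H](O)C[C@H]2[C@]12OC(=O)[C@](C)(C(=O)C[C@H]1O)[C@H]2[C@@H]3C(=O)O | target

**Totals**
Total step count: 9. Longest linear sequence: 9 steps (fully linear from 1).

**Three steps most likely to fail**

Step 7 (cationic 1,2-shift). The bridged cation can also be captured at C13 (return to the atisane alcohol) or at C17 (cyclopropylcarbinol), so the kinetic share of the 12α-ol may be modest. Fallback, from 10, back to the route at 12: replace intermolecular water capture by ion-pair return. Alcohol 10 is acylated (TFAA, pyridine) to the 13-O-trifluoroacetate F4. Heating F4 in hexafluoroisopropanol with 2,6-di-tert-butylpyridine ionises it with the same C12–C16 participation. The trifluoroacetate then collapses within the tight ion pair onto C12, anti to the migrating C16 (a formal dyotropic interchange of C16 and acyloxy), giving the 12α-trifluoroacetate of the rearranged MOM ester F5. Mild NaHCO3 in MeOH–H2O removes the trifluoroacetyl group to give 12, whose MOM ester is cleaved with dilute aqueous acid as in step 7.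

Step 5 (Pd(II) closure of the bridged bicyclo[2.2.2] ring). Saegusa dehydrogenation to the C11–C12 enone may outrun the 6-exo bridging insertion. Fallback, from 8, back to the route at 9: switch from organopalladium to a free-radical atom-transfer cyclisation. Enol ether 8 is iodinated with NIS (THF, –78 °C) to the 12-iodo ketone F1. Et3B/air in benzene then starts an iodine-atom-transfer chain: the electrophilic C12 α-keto radical adds 6-exo to the electron-rich allyl group and the primary C17 radical abstracts iodine, giving the 17-iodo-16,17-dihydro ent-atisan-13-one F2. DBU in toluene eliminates HI (the only β-hydrogen is on C16) to give 9.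

Step 6 (ketone versus enone reduction). The C3 enone carbonyl is activated by the adjacent lactone carbonyl and may be reduced as well. Fallback, from 9, back to the route at 10: give up chemoselective reduction and use over-reduction followed by selective re-oxidation. NaBH4/CeCl3 (MeOH, –40 °C) reduces both carbonyls to the 3,13-diol F3 (the C3 epimer does not matter). MnO2, as in step 3, then re-oxidises only the allylic C3 alcohol to give 10.

**Further compounds**
F1 | step 5 | 12-iodo derivative of ketone 7 (C12 epimers, one shown) | C=CC[C@]23CC(=O)[C@@H](I)C[C@H]2[C@]12OC(=O)[C@](C)(C(=O)C=C1)[C@H]2[C@@H]3C(=O)OCOC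
F2 | step 5 | 17-iodo-16,17-dihydro derivative of 9 (C16 epimers, one shown) | IC[C@@H]1C[C@]23CC(=O)[C@H]1C[C@H]2[C@]12OC(=O)[C@](C)(C(=O)C=C1)[C@H]2[C@@H]3C(=O)OCOC
F3 | step 6 | 3,13-diol from over-reduction of 9 (3β-OH shown, 13-OH as in 10) | C=C1C[C@]23C[C@@H](O)[C@H]1C[C@H]2[C@]12OC(=O)[C@](C)([C@@H](O)C=C1)[C@H]2[C@@H]3C(=O)OCOC
F4 | step 7 | 13-O-trifluoroacetate of 10 | C=C1C[C@]23C[C@@H](OC(=O)C(F)(F)F)[C@H]1C[C@H]2[C@]12OC(=O)[C@](C)(C(=O)C=C1)[C@H]2[C@@H]3C(=O)OCOC
F5 | step 7 | 12α-O-trifluoroacetate of 12 | C=C1C[C@]23C[C@H]1[C@@H](OC(=O)C(F)(F)F)C[C@H]2[C@]12OC(=O)[C@](C)(C(=O)C=C1)[C@H]2[C@@H]3C(=O)OCOC
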